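With the benzene ring numbered C1 (formyl), C2 and C3 (OH), C4 (H), C5 (side chain) and C6 (OH), the acyl-bearing C1 lies between the oxygenated C2 and C6, which is what a 1,3,5-tricarbonyl chain leaves behind when it folds once; only the C3 oxygen is additional. The ring is therefore opened at C4–C5 and C1–C2. A single Lewis acid operation joins the 1,3-bis(silyloxy)diene of a β-keto thioester, whose terminal carbon already bears the complete (S)-configured C15 ester chain, to methyl 2,3-dimethoxyacrylate and aromatizes the adduct. The thioester is the latent aldehyde, the C3 methyl ether the latent hydroxyl.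

Key step: step 12

Remark: chain positions follow the dodecadienoic acid numbering; C2 of the chain is the only stereocentre and lies α to an ester, so strong base is kept away from it (n-BuLi below the amount of enolate in step 9, amine/silyl triflate enolization in step 11).
Assumption: diene 19 and acrylate 17 are drawn as single geometric isomers; these enol ether geometries are erased in step 12, so isomer mixtures should serve equally.

Step 1
Reactants: 1 (2E,6E)-farnesol
Product: 2 (2E,6E)-farnesyl acetate
Conditions: Ac2O, pyridine, DMAP (cat.), CH2Cl2, 0 °C → rt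
Reagents that add atoms: acetic anhydride, CC(=O)OC(C)=O
Why: DMAP-catalysed acyl transfer (esterification) masks the primary allylic hydroxyl, so that the later Ru-catalysed hydrogenation finds no free allylic alcohol to direct it to the C2–C3 alkene of the farnesyl unit.

Step 2
Reactants: 2 (2E,6E)-farnesyl acetate
Product: 3 (2E,6E,10E)-12-hydroxy-3,7,11-trimethyldodeca-2,6,10-trien-1-yl acetate
Conditions: SeO2 (cat.), t-BuOOH, salicylic acid (cat.), CH2Cl2, rt
Reagents that add atoms: selenium dioxide, O=[Se]=O (oxygen donor); tert-butyl hydroperoxide, CC(C)(C)OO (terminal oxidant that restores it)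
Why: The ene reaction/[2,3]-sigmatropic shift of the Riley allylic oxidation takes place at the most electron-rich terminal alkene and gives the (E)-allylic alcohol; any enal 4 formed by over-oxidation is carried along, because step 3 makes 4 anyway.

Step 3
Reactants: 3 (2E,6E,10E)-12-hydroxy-3,7,11-trimethyldodeca-2,6,10-trien-1-yl acetate
Product: 4 (2E,6E,10E)-3,7,11-trimethyl-12-oxododeca-2,6,10-trien-1-yl acetate
Conditions: MnO2 (activated, excess), CH2Cl2, rt
Reagents that add atoms: none
Why: MnO2 oxidizes only the allylic primary alcohol (allylic alcohol oxidation) and should leave the acetate and the isolated alkenes untouched.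

Step 4
Reactants: 4 (2E,6E,10E)-3,7,11-trimethyl-12-oxododeca-2,6,10-trien-1-yl acetate
Product: 5 (2E,6E,10E)-12-acetoxy-2,6,10-trimethyldodeca-2,6,10-trienoic acid
Conditions: NaClO2, NaH2PO4, 2-methyl-2-butene, t-BuOH/H2O, 0 °C → rt
Reagents that add atoms: sodium chlorite, [Na+].[O-]Cl=O
Why: The Pinnick oxidation converts the enal into the (E)-2-methyl-2-enoic acid without moving the double bond, while excess 2-methyl-2-butene removes the HOCl that would otherwise attack the chain alkenes.

Step 5
Reactants: 5 (2E,6E,10E)-12-acetoxy-2,6,10-trimethyldodeca-2,6,10-trienoic acid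
Product: 6 (2S,6E,10E)-12-acetoxy-2,6,10-trimethyldodeca-6,10-dienoic acid
Conditions: Ru(OAc)2[(S)-H8-BINAP] (1 mol %), H2 (3 atm), MeOH, 20 °C
Reagents that add atoms: none
Why: Carboxylate-directed Ru–BINAP-type asymmetric hydrogenation should reduce only the acid-conjugated alkene and set C2 as S, the (S)-ligand being chosen by analogy with tiglic acid, which this catalyst class reduces to (S)-2-methylbutanoic acid and which has the same substituent pattern and CIP ranking at C2; the allylic acetate and the isolated trisubstituted alkenes offer the metal no binding site.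

Step 6
Reactants: 6 (2S,6E,10E)-12-acetoxy-2,6,10-trimethyldodeca-6,10-dienoic acid
Product: 8 methyl (2S,6E,10E)-12-hydroxy-2,6,10-trimethyldodeca-6,10-dienoate, via potassium hydroxy carboxylate 7 (not isolated)
Conditions: K2CO3, MeOH, rt; evaporate; MeI, DMF, rt
Reagents that add atoms: iodomethane, CI
Why: Carbonate-mediated methanolysis (transesterification) frees the allylic alcohol while the acid rests as its non-enolizable carboxylate, which iodomethane then O-alkylates (SN2 esterification), so C2 is never an ester in the presence of methoxide.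

Step 7
Reactants: 8 methyl (2S,6E,10E)-12-hydroxy-2,6,10-trimethyldodeca-6,10-dienoate
Product: 9 methyl (2S,6E,10E)-12-bromo-2,6,10-trimethyldodeca-6,10-dienoate
Conditions: CBr4, PPh3, CH2Cl2, 0 °C
Reagents that add atoms: carbon tetrabromide, BrC(Br)(Br)Br
Why: The Appel reaction displaces the alkoxyphosphonium group of the primary allylic alcohol by bromide in an SN2 step, so neither allylic transposition nor E/Z isomerization is expected at 0 °C and the ester is inert.

Step 8
Reactants: 10 2,2,6-trimethyl-4H-1,3-dioxin-4-one
Product: 12 S-ethyl 3-oxobutanethioate, via acetylketene 11 (not isolated)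
Conditions: EtSH (3 equiv), toluene, 110 °C, sealed tube
Reagents that add atoms: ethanethiol, CCS
Why: Thermal retro-[4+2] cleavage of the dioxinone releases acetone and acetylketene, which the thiol captures by addition to give the β-keto thioester (acylketene trapping).

Step 9
Reactants: 12 S-ethyl 3-oxobutanethioate; 9 methyl (2S,6E,10E)-12-bromo-2,6,10-trimethyldodeca-6,10-dienoate
Product: 14 methyl (2S,6E,10E)-16-(ethylsulfanyl)-2,6,10-trimethyl-14,16-dioxohexadeca-6,10-dienoate, via thioester dianion 13 (not isolated)
Conditions: 12 (1.5 equiv), NaH (1.5 equiv), THF, 0 °C; n-BuLi (1.4 equiv), −78 → −30 °C; 9 (1.0 equiv), −78 → −20 °C; aq. NH4Cl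
Reagents that add atoms: none
Why: In this γ-alkylation of a β-keto (thio)ester dianion the terminal carbanion should displace the primary allylic bromide by SN2 faster than it can attack or deprotonate the remote α-branched ester, and keeping n-BuLi below the amount of enolate together with the cold quench protects C2.

Step 10
Reactants: 15 methyl methoxyacetate
Product: 17 methyl (Z)-2,3-dimethoxyacrylate, via sodium formyl enolate 16 (not isolated)
Conditions: HCO2Me, NaH, THF, 0 °C → rt; then Me2SO4, DMF, rt
Reagents that add atoms: methyl formate, COC=O; dimethyl sulfate, COS(=O)(=O)OC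
Why: Crossed Claisen formylation gives the stabilized formyl enolate, which the hard electrophile dimethyl sulfate methylates on oxygen in DMF (enol ether formation).

Step 11
Reactants: 14 methyl (2S,6E,10E)-16-(ethylsulfanyl)-2,6,10-trimethyl-14,16-dioxohexadeca-6,10-dienoate
Product: 19 methyl (2S,6E,10E,13Z,15Z)-16-(ethylsulfanyl)-2,6,10-trimethyl-14,16-bis(trimethylsilyloxy)hexadeca-6,10,13,15-tetraenoate, via mono(trimethylsilyl) enol ether 18 (not isolated)
Conditions: Me3SiOTf (2.2 equiv), Et3N (3 equiv), Et2O, 0 °C; pentane, removal of the ammonium salt, used crude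
Reagents that add atoms: trimethylsilyl trifluoromethanesulfonate, C[Si](C)(C)OS(=O)(=O)C(F)(F)F
Why: Soft enolization (silyl triflate/amine silyl enol ether formation) silylates the 1,3-dicarbonyl enol and then removes the γ-proton of the O-silylated vinylogous thioester to give the 1,3-bis(silyloxy)diene, while an isolated α-branched methyl ester is silylated far more slowly by this reagent pair and no strong base is present, so C2 should keep its configuration.

Step 12
Reactants: 19 methyl (2S,6E,10E,13Z,15Z)-16-(ethylsulfanyl)-2,6,10-trimethyl-14,16-bis(trimethylsilyloxy)hexadeca-6,10,13,15-tetraenoate; 17 methyl (Z)-2,3-dimethoxyacrylate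
Product: 21 methyl (2S,6E,10E)-12-[3-(ethylsulfanylcarbonyl)-2,4-dihydroxy-5-methoxyphenyl]-2,6,10-trimethyldodeca-6,10-dienoate, via open-chain adduct 20 (not isolated)
Conditions: 17 (1.5 equiv), TiCl4 (1.5 equiv), 2,6-di-tert-butyl-4-methylpyridine (0.2 equiv), 4 Å MS, CH2Cl2, −78 °C; 19, −78 → 20 °C; then 1 M aq. HCl, 0 °C
Reagents that add atoms: none
Why: Proposed new method: TiCl4 chelates the α-methoxy and ester carbonyl oxygens of 17, the terminal carbon of diene 19 (future C5) adds to the β-carbon (future C4) in a Mukaiyama–Michael step and methoxide is expelled to give 20, whose titanium-chelated 1,3-dicarbonyl enolate then acylates its central carbon (future C1) with the acrylate ester (Claisen condensation), and loss of the second methanol with two enolizations leaves the benzene ring. The closest known reaction type is the TiCl4-mediated formal [3+3] cyclocondensation of 1,3-bis(silyloxy)-1,3-dienes with 3-alkoxy- or 3-silyloxy-enones to salicylates; new are the 2,3-dialkoxyacrylate as the three-carbon partner and an ester as the second acceptor. The benzene ring closes at C1–C2 by a 6-(enolendo)-exo-trig acylation. No stereocentre is created, since the sp3 carbon of 20 becomes aromatic, and the C2 centre of the chain is remote from all reacting sites. The step needs attack of the diene terminus at the β-carbon and not at the ester, secured by the higher nucleophilicity of that terminus and the vinylogous activation of the β-position, and C- over O-acylation in the closure, favoured by the chelated enolate and made irreversible by aromatization. The geometry of the new alkene in 20 should not limit closure because the doubly activated C–H next to it lets the double bond move in and out of conjugation, and the hindered pyridine takes up HCl so that the trisubstituted alkenes and the ortho-allyl phenol survive.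

Step 13
Reactants: 21 methyl (2S,6E,10E)-12-[3-(ethylsulfanylcarbonyl)-2,4-dihydroxy-5-methoxyphenyl]-2,6,10-trimethyldodeca-6,10-dienoate
Product: 22 methyl (2S,6E,10E)-12-(3-formyl-2,4-dihydroxy-5-methoxyphenyl)-2,6,10-trimethyldodeca-6,10-dienoate
Conditions: Pd/C (10 wt %), Et3SiH, acetone, rt
Reagents that add atoms: none
Why: In the Fukuyama reduction zerovalent palladium inserts into the acyl–sulfur bond and the silane delivers hydride, which should stop at the aldehyde and leave the methyl ester, the phenols and the trisubstituted alkenes unchanged.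

Step 14
Reactants: 22 methyl (2S,6E,10E)-12-(3-formyl-2,4-dihydroxy-5-methoxyphenyl)-2,6,10-trimethyldodeca-6,10-dienoate
Product: 23 (2S,6E,10E)-12-(3-formyl-2,4-dihydroxy-5-methoxyphenyl)-2,6,10-trimethyldodeca-6,10-dienoic acid
Conditions: LiOH, THF/H2O, rt, argon; then 1 M HCl
Reagents that add atoms: lithium hydroxide, [Li+].[OH-]
Why: Saponification (acyl–oxygen cleavage by hydroxide) of the unhindered methyl ester should proceed at room temperature without appreciable enolization at C2, the aldehyde being protected as its vinylogous phenoxide and air being excluded because that phenoxide is oxidizable.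

Step 15
Reactants: 23 (2S,6E,10E)-12-(3-formyl-2,4-dihydroxy-5-methoxyphenyl)-2,6,10-trimethyldodeca-6,10-dienoic acid
Product: 25 (2S,6E,10E)-12-(3-formyl-2,4,5-trihydroxyphenyl)-2,6,10-trimethyldodeca-6,10-dienoic acid, via hydroxyquinone 24 (not isolated)
Conditions: (NH4)2Ce(NO3)6 (2.2 equiv), MeCN/H2O, 0 °C, short contact; then aq. Na2S2O4, EtOAc, rt, argon
Reagents that add atoms: water, O
Why: Oxidative demethylation of the 4-methoxyphenol unit (C6 hydroxyl para to the C3 methyl ether) by tetravalent cerium should give the hydroxyquinone with loss of methanol, water supplying the new C3 oxygen, and dithionite reduction (quinone to hydroquinone) then releases the air-sensitive hydroxyquinol under reducing conditions that isolated trisubstituted alkenes tolerate.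

Compound list
1 | (2E,6E)-farnesol, (2E,6E)-3,7,11-trimethyldodeca-2,6,10-trien-1-ol | CC(C)=CCC/C(C)=C/CC/C(C)=C/CO | starting material
2 | (2E,6E)-farnesyl acetate | CC(C)=CCC/C(C)=C/CC/C(C)=C/COC(C)=O | intermediate
3 | (2E,6E,10E)-12-hydroxy-3,7,11-trimethyldodeca-2,6,10-trien-1-yl acetate | OC/C(C)=C/CC/C(C)=C/CC/C(C)=C/COC(C)=O | intermediate
4 | (2E,6E,10E)-3,7,11-trimethyl-12-oxododeca-2,6,10-trien-1-yl acetate | O=C/C(C)=C/CC/C(C)=C/CC/C(C)=C/COC(C)=O | intermediate
5 | (2E,6E,10E)-12-acetoxy-2,6,10-trimethyldodeca-2,6,10-trienoic acid | OC(=O)/C(C)=C/CC/C(C)=C/CC/C(C)=C/COC(C)=O | intermediate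
6 | (2S,6E,10E)-12-acetoxy-2,6,10-trimethyldodeca-6,10-dienoic acid | CC(=O)OC/C=C(\C)CC/C=C(\C)CCC[C@H](C)C(O)=O | intermediate
7 | potassium (2S,6E,10E)-12-hydroxy-2,6,10-trimethyldodeca-6,10-dienoate | [K+].OC/C=C(\C)CC/C=C(\C)CCC[C@H](C)C([O-])=O | intermediate (not isolated)
8 | methyl (2S,6E,10E)-12-hydroxy-2,6,10-trimethyldodeca-6,10-dienoate | OC/C=C(\C)CC/C=C(\C)CCC[C@H](C)C(=O)OC | intermediate
9 | methyl (2S,6E,10E)-12-bromo-2,6,10-trimethyldodeca-6,10-dienoate | BrC/C=C(\C)CC/C=C(\C)CCC[C@H](C)C(=O)OC | intermediate
10 | 2,2,6-trimethyl-4H-1,3-dioxin-4-one | CC1=CC(=O)OC(C)(C)O1 | starting material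
11 | acetylketene (but-1-ene-1,3-dione) | CC(=O)C=C=O | intermediate (not isolated)
12 | S-ethyl 3-oxobutanethioate (S-ethyl acetothioacetate) | CCSC(=O)CC(C)=O | intermediate
13 | sodium lithium (1Z)-1-(ethylsulfanyl)buta-1,3-diene-1,3-diolate (dianion of 12) | [Na+].[Li+].CCS/C([O-])=C\C([O-])=C | intermediate (not isolated)
14 | methyl (2S,6E,10E)-16-(ethylsulfanyl)-2,6,10-trimethyl-14,16-dioxohexadeca-6,10-dienoate | CCSC(=O)CC(=O)CC/C=C(\C)CC/C=C(\C)CCC[C@H](C)C(=O)OC | intermediate
15 | methyl methoxyacetate | COCC(=O)OC | starting material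
16 | sodium (Z)-2,3-dimethoxy-3-oxoprop-1-en-1-olate | [Na+].[O-]/C=C(\OC)C(=O)OC | intermediate (not isolated)
17 | methyl (Z)-2,3-dimethoxyacrylate | CO/C=C(\OC)C(=O)OC | intermediate
18 | methyl (2S,6E,10E,14Z)-16-(ethylsulfanyl)-2,6,10-trimethyl-16-oxo-14-(trimethylsilyloxy)hexadeca-6,10,14-trienoate | CCSC(=O)/C=C(\O[Si](C)(C)C)CC/C=C(\C)CC/C=C(\C)CCC[C@H](C)C(=O)OC | intermediate (not isolated)
19 | methyl (2S,6E,10E,13Z,15Z)-16-(ethylsulfanyl)-2,6,10-trimethyl-14,16-bis(trimethylsilyloxy)hexadeca-6,10,13,15-tetraenoate | CCS/C(O[Si](C)(C)C)=C\C(O[Si](C)(C)C)=C\C/C=C(\C)CC/C=C(\C)CCC[C@H](C)C(=O)OC | intermediate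
20 | methyl (2E,6Z)-7-(ethylsulfanyl)-2-methoxy-4-[(2E,6E,11S)-12-methoxy-3,7,11-trimethyl-12-oxododeca-2,6-dien-1-yl]-5-oxo-7-(trimethylsilyloxy)hepta-2,6-dienoate (both C4 epimers; drawn in the geometry that can close) | CCS/C(O[Si](C)(C)C)=C\C(=O)C(C/C=C(\C)CC/C=C(\C)CCC[C@H](C)C(=O)OC)/C=C(/OC)C(=O)OC | intermediate (not isolated)
21 | methyl (2S,6E,10E)-12-[3-(ethylsulfanylcarbonyl)-2,4-dihydroxy-5-methoxyphenyl]-2,6,10-trimethyldodeca-6,10-dienoate | CCSC(=O)c1c(O)c(C/C=C(\C)CC/C=C(\C)CCC[C@H](C)C(=O)OC)cc(OC)c1O | intermediate
22 | methyl (2S,6E,10E)-12-(3-formyl-2,4-dihydroxy-5-methoxyphenyl)-2,6,10-trimethyldodeca-6,10-dienoate | O=Cc1c(O)c(C/C=C(\C)CC/C=C(\C)CCC[C@H](C)C(=O)OC)cc(OC)c1O | intermediate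
23 | (2S,6E,10E)-12-(3-formyl-2,4-dihydroxy-5-methoxyphenyl)-2,6,10-trimethyldodeca-6,10-dienoic acid | O=Cc1c(O)c(C/C=C(\C)CC/C=C(\C)CCC[C@H](C)C(O)=O)cc(OC)c1O | intermediate
24 | (2S,6E,10E)-12-(5-formyl-4-hydroxy-3,6-dioxocyclohexa-1,4-dien-1-yl)-2,6,10-trimethyldodeca-6,10-dienoic acid | O=CC1=C(O)C(=O)C=C(C/C=C(\C)CC/C=C(\C)CCC[C@H](C)C(O)=O)C1=O | intermediate (not isolated)
25 | (2S,6E,10E)-12-(3-formyl-2,4,5-trihydroxyphenyl)-2,6,10-trimethyldodeca-6,10-dienoic acid | C/C(=C\Cc1cc(O)c(O)c(C=O)c1O)CC/C=C(\C)CCC[C@H](C)C(=O)O | target

Total step count: 15. Longest linear sequence: 13 steps (steps 1–7, 9, 11, 12, 13, 14, 15).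

Steps most likely to fail

1. Step 12 (proposed new method). What may go wrong: the electron-rich dialkoxyacrylate may not accept the diene before the diene is desilylated; the closure may stop at the open chain or turn to O-acylation; acid from the titanium reagent may add to the chain alkenes or close the phenol onto the neighbouring alkene. Fallback (known chemistry; the arene is made first and the chain attached afterwards): it sets out from bromide 9 and comes back to the route at 22. 1,2,4-Trimethoxybenzene F1 is lithiated between its 2- and 4-methoxy groups (n-BuLi, THF, 0 °C) and formylated with DMF to 2,3,6-trimethoxybenzaldehyde F2. The two ethers flanking the formyl group are cleaved with chelation assistance (AlCl3, CH2Cl2, rt) to 2,6-dihydroxy-3-methoxybenzaldehyde F3. The sodium phenoxide of F3 (NaH, toluene, 0 °C → rt) is C-allylated by 9 at C5, its only free position ortho or para to a phenoxide oxygen, which gives 22 and leaves steps 14 and 15 as they are.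

2. Step 11. What may go wrong: the second silylation may stay incomplete, the moisture-sensitive diene may hydrolyse on handling, or slow enolization of the remote ester may erode the configuration at C2. Fallback (the chain is taken out of the enolization chemistry): it sets out from 12 and 9 and comes back at 21. Thioester 12 is bis-silylated under the conditions of step 11 to (1Z)-1-(ethylsulfanyl)-1,3-bis(trimethylsilyloxy)buta-1,3-diene F4, which is condensed with 17 as in step 12 to S-ethyl 2,6-dihydroxy-3-methoxybenzenecarbothioate F5. The sodium phenoxide of F5 (NaH, toluene, 0 °C → rt) is C-allylated by bromide 9 at C5, giving 21.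

3. Step 15. What may go wrong: over-oxidation or decomposition while the electrophilic formyl hydroxyquinone is present, oxidative cyclization of the phenol onto the neighbouring alkene, or re-oxidation of the hydroxyquinol by air during isolation. Fallback (non-oxidative unmasking): it sets out from 23 and comes back at 25. AlCl3 and pyridine in CH2Cl2 at reflux form the aluminium chelate between the C2 phenoxide and the C3 ether oxygen, and chloride removes the methyl group, a known way to turn 2-hydroxy-3-methoxybenzaldehydes into catechols. Pyridine buffers the HCl, and no new compound lies on this path.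

Further compounds
F1 | step 12 | 1,2,4-trimethoxybenzene | COc1ccc(OC)c(OC)c1
F2 | step 12 | 2,3,6-trimethoxybenzaldehyde | COc1ccc(OC)c(C=O)c1OC
F3 | step 12 | 2,6-dihydroxy-3-methoxybenzaldehyde | COc1ccc(O)c(C=O)c1O
F4 | step 11 | (1Z)-1-(ethylsulfanyl)-1,3-bis(trimethylsilyloxy)buta-1,3-diene | CCS/C(O[Si](C)(C)C)=C\C(O[Si](C)(C)C)=C
F5 | step 11 | S-ethyl 2,6-dihydroxy-3-methoxybenzenecarbothioate | CCSC(=O)c1c(O)ccc(OC)c1O
F0 | step 15 | none | none
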